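## The problem

The target is a coumaronochromone: an isoflavone (rings A and B the chromone, ring D the 3-aryl group) whose C2 and C2' are bridged by oxygen to form the furan ring C, so that rings A to D make one flat, electron-rich benzofuro[2,3-b]chromen-4-one. Two dimethylpyran rings are fused to it: the chromene ring F through O7 and C8 of ring A, and the 3'',4''-dihydroxy-2'',2''-dimethyldihydropyran ring E through C3' and O4' of ring D. Ring A is fully substituted (5-OH, 6-Me, 7-O, 8-C), so the synthesis must decide which of the two oxygens beside the carbonyl-bearing carbon closes ring B (6-methyl or 8-methyl series) and which oxygen closes ring F. The only stereocentres are the adjacent carbinol carbons C3'' (R) and C4'' (S), trans on ring E; the rest of the molecule is planar and cannot relay chirality, so one centre must come from a reagent or catalyst and is then the only handle on the other. The C4'' hydroxyl is benzylic on a carbon flanked by the oxygen-bearing carbons C2' and C4' and will ionise in acid (epimerisation, solvolysis, dehydration). The ring F alkene is the same kind of 2,2-dimethylchromene double bond that an oxidative route to ring E would have to functionalise, and ring D is a hydroxyquinol ether that over-oxidises easily. The feature that allows a short endgame is that ring E is held by just two bonds, C3'–C4'' and O4'–C2''. C3' is the only free carbon ortho to O4' once O5' is capped, and C2''(Me)2–C3''(OH)–C4''(OH) is an epoxidised prenal in disguise, its aldehyde carbon destined for C3' and its tertiary epoxide carbon for O4'.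

## Retrosynthesis

**29 to 28 (O5'–allyl).** The last operation must be non-acidic because of the C4'' carbinol. An acetal on O5' would need acid, a benzyl ether would need hydrogenolysis in the presence of the ring F alkene, and a silyl ether beside the 4'-phenoxide could migrate during the key step. An allyl ether is inert to base, Lewis acid and DDQ and leaves with zerovalent palladium and an amine, so 28 is the 5'-O-allyl ether of 29.

**28 to 25 and 22 (C3'–C4'' and O4'–C2'').** Cutting both bonds that hold ring E removes the ring and both stereocentres in one move and leaves the achiral, flat phenol 25 and the five-carbon epoxy aldehyde 22. The neighbouring cuts are weaker. Oxidising a ring E alkene cannot be done selectively once ring F is present, and a C3''–C4'' cut puts carbon where oxygen is needed at C4''. Forward, magnesium phenoxide 26 must add through C3' to the aldehyde with threo selectivity to give 27, and the 4'-oxygen must then open the epoxide at its tertiary carbon (6-endo). The C3''–O bond is never broken, so the configuration of 22 becomes that of C3'' and, through chelation, dictates C4''.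

**22 to 21 to 20 (aldehyde oxidation level, epoxide C–O bonds).** The aldehyde 22 comes from epoxy alcohol 21 by a neutral oxidation, and 21 from prenol 20 by Sharpless epoxidation. The single stereocentre is bought in one catalytic step from an achiral C5 alcohol. The 2S aldehyde is required, which corresponds to the 2R alcohol.

**25 to 24 to 23 (O2'–C2 bond of ring C).** Opening the furan ring gives the 2'-hydroxyisoflavone 24, whose dehydrogenative cyclisation to a coumaronochromone is the biomimetic route to this ring system. Compared with closing ring B last, this keeps all carbon–carbon bond formation in one robust cross-coupling. Phenol 24 comes from 23 by removing two methoxymethyl groups; the acid needed is harmless at this stage because no ionisable carbinol is yet present. This is why acetals protect O2' and O4' while allyl protects O5'.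

**23 to 11 and 19 (C3–C1').** The isoflavone bond is cut to the 3-iodochromone 11 (rings A, B and F) and the arylboronate 19 (ring D). A Suzuki–Miyaura coupling joins two pieces of similar size, and ring F is already in place, so no chromene has to be made in the presence of the electron-rich ring D.

**11 to 9 and 10, 9 to 8 (ring F: C8–C and O7–C bonds).** Ring F is removed as prenal 10 from the 5,7-dihydroxy-6-methylchromone 9. In 9 the 5-hydroxyl is chelated and its ortho carbon C6 carries the methyl, so the annulation can only occur at O7/C8. Diol 9 comes from the bis-isopropyl ether 8, which is cleaved by BCl3 without touching the vinyl iodide.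

**8 to 7 to 6 to 4 (ring B: O1–C2 and the C2 carbon; C4a–acyl bond).** Iodine-induced cyclisation of enaminone 7 forms ring B and installs the iodide together. Enaminone 7 comes from methyl ketone 6, and 6 from phenol 4 by Hoesch acylation through ketiminium salt 5. The requirement is that only one oxygen beside the acyl carbon is free in 6, and that it is the one next to the ring hydrogen, so that the methyl ends at C6 and not C8.

**4 to 2 to 1 (C8a–O bond).** A ring A precursor that already carries all three oxygens would leave two unequal hydroxyls beside the acyl carbon and an ambiguous ring closure. Instead the third oxygen is introduced last into the symmetric diether 2. Sterically governed C–H borylation can only reach the hydrogen para to the methyl, and oxidation of boronate 3 gives phenol 4. In 4 the free hydroxyl is unique and both of its ortho carbons are equivalent, so acylation, ring B closure and ring F annulation are all regiochemically forced. Diether 2 is the bis-isopropyl ether of 2-methylresorcinol 1.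

**19 to 17 to 16 to 13 to 12 (ring D).** The boronate 19 comes from bromide 17 by bromine–lithium exchange (aryllithium 18). Bromide 17 is the allyl ether of phenol 16, which comes from the symmetric dibromide 13 by exchange of one bromine (aryllithium 14), borylation (15) and oxidation. Dibromide 13 is the bis-methoxymethyl ether of 4,6-dibromobenzene-1,3-diol 12, whose substitution pattern already matches C1', C2'-O, C4'-O and C5'.

## Roads not taken

**Alternative 1:** Ring B is cut last, at C3–C4 and O1–C2. In the forward sense the 3-lithiated 2-(methylsulfanyl)benzofuran A2 already holds rings C, D and E with the diol as a bis-silyl ether. It would attack the lactone carbonyl of the ring A/F salicylate acetonide A3; collapse of the acetal frees the ring A phenoxide, which displaces methanethiolate from C2 and closes the pyranone to give the fully protected target A1.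
- Merits: it is the most convergent of the four plans, it fixes the ring A regiochemistry inside A3, and ring E can be made on a small benzofuran where no second chromene competes, so the diol could come from well-tried alkene oxidation.
- Weak points: 3-lithiobenzofurans open to alkynyl phenoxides unless kept very cold, the carbonyl of A3 is flanked by two ortho substituents, and the aryl ketone formed is a better electrophile than the lactone. A1 also carries four protecting groups of two kinds, so two more steps follow, one of them acidic acetal cleavage on a molecule containing the ionisable C4''–O bond.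
- Comparison: in convergence and in the security of the stereochemistry this road is at least as good as the chosen plan. The chosen plan sets against it stereocentres that never meet an organolithium or an acid, a single neutral deprotection at the end, and a routine enaminone closure of ring B.

**Alternative 2:** Ring E is cut at C3''–C4'', with C4'' at the wrong oxidation level. Proline would close the dialdehyde A5: the enamine of the arylacetaldehyde arm adds to the non-enolisable alpha-aryloxy aldehyde (6-enolexo aldol) and gives the trans 3-hydroxy-4-formylchromane A4.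
- Merits: both centres come from a cheap catalyst and an achiral precursor. That catalyst economy is better than in the chosen plan, which uses a stoichiometric chiral building block (though one made in two steps).
- Weak points: C4'' ends up bearing a formyl group that must be exchanged for hydroxyl with retention (a Baeyer–Villiger step on an alpha-branched aldehyde, where hydrogen migration competes). A4 is epimerisable at its benzylic, formyl-bearing carbon, and the arylacetaldehyde arm of A5 self-condenses easily. The whole tetracyclic core, ring F included, would then have to be built onto A4 over ten or more steps with the diol protected throughout.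
- Comparison: the chosen plan forms C4'' directly as a carbinol and does so one step before the end.

**Alternative 3:** Both C–O bonds of the diol are cut, leading back to the ring E chromene A7 at a stage without ring F. Jacobsen–Katsuki epoxidation with a chiral Mn(salen)Cl complex would give epoxide A8, and water would open it at the benzylic carbon with inversion to the trans-diol A6.
- Merits: this epoxidation is the best-precedented enantioselective reaction for a 2,2-dimethylchromene, catalytic and usually highly selective. In that respect this road is stronger than the chosen one, whose key step has no direct precedent.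
- Weak points: the step must precede ring F because the two chromene alkenes cannot be told apart, so ring F has to be annulated afterwards onto a compound containing the acid- and heat-sensitive diol. Hydrolysis of A8 passes through a cation stabilised by two ortho oxygens, so the trans to cis outcome is not under control. The acetates on O7 and O5' of A6 still have to be differentiated and removed.
- Comparison: the chosen plan sets against the better precedent a trans relationship that follows from the mechanism (the C3''–O bond is never broken and C4'' is set by chelation), the freedom to carry ring F from the start, and a one-step endgame.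

Key step: step 17

Remark on the chemistry: the SMILES is read as the (3''R,4''S)-trans-diol. Isoflavone locants are used throughout (rings A/B = chromone, ring C = furan closed by the C2–O–C2' bridge, ring D = its benzo ring, ring E = diol-bearing pyran on C3'/O4', ring F = chromene on O7/C8). 4,6-Dibromobenzene-1,3-diol is taken as a purchasable source of ring D.

Step 1
Reactants: 1 2-methylbenzene-1,3-diol (2-methylresorcinol)
Product: 2 2-methyl-1,3-di(propan-2-yloxy)benzene
Conditions: 2-bromopropane (4 equiv), K2CO3, DMF, 70 °C
Reagents that add atoms: 2-bromopropane CC(C)Br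
Why: Williamson etherification of the two equivalent phenols; isopropyl ethers survive borylation, acylation and iodine and are later cleaved by BCl3 without harming a vinyl iodide.

Step 2
Reactants: 2 2-methyl-1,3-di(propan-2-yloxy)benzene
Product: 4 4-methyl-3,5-di(propan-2-yloxy)phenol, via aryl pinacol boronate 3 (not isolated)
Conditions: [Ir(OMe)(cod)]2 (1.5 mol %), 4,4'-di-tert-butyl-2,2'-bipyridine (3 mol %), B2pin2 (1.0 equiv), hexane, 80 °C; then 30% H2O2, aq. NaOH, THF, 0 °C
Reagents that add atoms: bis(pinacolato)diboron CC1(C)OB(OC1(C)C)B1OC(C)(C)C(C)(C)O1 (boron of intermediate 3); hydrogen peroxide OO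
Why: Sterically governed iridium-catalysed C–H borylation takes the only ring hydrogen without an ortho substituent (para to the methyl), and oxidation converts the C–B bond into C–O at the same carbon. The mirror symmetry of 2 leaves no regiochemical choice, and the new oxygen is the future O1 of the chromone.

Step 3
Reactants: 4 4-methyl-3,5-di(propan-2-yloxy)phenol
Product: 6 1-[6-hydroxy-3-methyl-2,4-di(propan-2-yloxy)phenyl]ethan-1-one, via ketiminium chloride 5 (not isolated)
Conditions: MeCN, ZnCl2, HCl (g), Et2O, 0 °C; then H2O, 90 °C
Reagents that add atoms: acetonitrile CC#N; water O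
Why: Houben–Hoesch acylation of a phloroglucinol diether followed by hydrolysis of the ketimine; the only free ring carbons are the two equivalent positions ortho to the hydroxyl, and the mild acid leaves the isopropyl ethers on. In 6 the free hydroxyl sits beside the ring hydrogen (future C8) while the oxygen beside the methyl stays capped.

Step 4
Reactants: 6 1-[6-hydroxy-3-methyl-2,4-di(propan-2-yloxy)phenyl]ethan-1-one
Product: 7 (2E)-3-(dimethylamino)-1-[6-hydroxy-3-methyl-2,4-di(propan-2-yloxy)phenyl]prop-2-en-1-one
Conditions: Me2NCH(OMe)2, toluene, 95 °C
Reagents that add atoms: N,N-dimethylformamide dimethyl acetal COC(OC)N(C)C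
Why: Condensation of the methyl ketone with the formamide acetal gives the trans enaminone, which supplies C2 of the chromone.

Step 5
Reactants: 7 (2E)-3-(dimethylamino)-1-[6-hydroxy-3-methyl-2,4-di(propan-2-yloxy)phenyl]prop-2-en-1-one
Product: 8 3-iodo-6-methyl-5,7-di(propan-2-yloxy)-4H-chromen-4-one
Conditions: I2, CHCl3, rt
Reagents that add atoms: iodine II
Why: Iodine-induced cyclisation of an o-hydroxyaryl enaminone: iodination at the enaminone alpha carbon, attack of the single free phenol on the iminium carbon and loss of dimethylamine. Ring B closes through the oxygen para to the methyl, which fixes the 6-methyl series.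

Step 6
Reactants: 8 3-iodo-6-methyl-5,7-di(propan-2-yloxy)-4H-chromen-4-one
Product: 9 5,7-dihydroxy-3-iodo-6-methyl-4H-chromen-4-one
Conditions: BCl3 (5 equiv), CH2Cl2, −78 °C to rt
Reagents that add atoms: none
Why: BCl3 cleaves aryl isopropyl ethers (the 5-ether fastest, through chelation to the carbonyl) and leaves the carbon–iodine bond intact.

Step 7
Reactants: 9 5,7-dihydroxy-3-iodo-6-methyl-4H-chromen-4-one; 10 3-methylbut-2-enal (prenal)
Product: 11 5-hydroxy-3-iodo-6,8,8-trimethyl-4H,8H-pyrano[2,3-h]chromen-4-one
Conditions: ethylenediammonium diacetate (20 mol %), toluene, reflux, Dean–Stark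
Reagents that add atoms: none
Why: Knoevenagel-type condensation at C8 followed by oxa-6π electrocyclisation (formal [3+3] chromene annulation of a phenol with an enal). C6 is blocked by the methyl and the 5-hydroxyl is held by the carbonyl, so only the angular O7/C8 pyran can form.

Step 8
Reactants: 12 4,6-dibromobenzene-1,3-diol
Product: 13 1,5-dibromo-2,4-bis(methoxymethoxy)benzene
Conditions: MOMCl, i-Pr2NEt, CH2Cl2, 0 °C to rt
Reagents that add atoms: chloromethyl methyl ether COCCl
Why: Standard acetal protection of both phenols; in the symmetric product either bromine may be exchanged.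

Step 9
Reactants: 13 1,5-dibromo-2,4-bis(methoxymethoxy)benzene
Product: 16 5-bromo-2,4-bis(methoxymethoxy)phenol, via aryllithium 14 (not isolated), via dimethyl arylboronate 15 (not isolated)
Conditions: n-BuLi (1.0 equiv), THF, −78 °C; B(OMe)3, −78 to 0 °C; then 30% H2O2, aq. NaOH, 0 °C
Reagents that add atoms: trimethyl borate COB(OC)OC (boron of intermediate 15); hydrogen peroxide OO
Why: Bromine–lithium exchange of one of two equivalent bromides, borylation and oxidative conversion of C–B into C–O give the mono-phenol that becomes O5'. The second exchange is disfavoured once the ring carries a carbanion.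

Step 10
Reactants: 16 5-bromo-2,4-bis(methoxymethoxy)phenol
Product: 17 1-bromo-2,4-bis(methoxymethoxy)-5-(prop-2-en-1-yloxy)benzene
Conditions: allyl bromide, K2CO3, acetone, reflux
Reagents that add atoms: allyl bromide C=CCBr
Why: Williamson etherification; the allyl ether is the one protecting group still present at the end and is chosen because it can be removed under neutral palladium catalysis.

Step 11
Reactants: 17 1-bromo-2,4-bis(methoxymethoxy)-5-(prop-2-en-1-yloxy)benzene
Product: 19 2-[2,4-bis(methoxymethoxy)-5-(prop-2-en-1-yloxy)phenyl]-4,4,5,5-tetramethyl-1,3,2-dioxaborolane, via aryllithium 18 (not isolated)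
Conditions: n-BuLi, THF, −78 °C; 2-isopropoxy-4,4,5,5-tetramethyl-1,3,2-dioxaborolane, −78 °C to rt; aq. NH4Cl
Reagents that add atoms: 2-isopropoxy-4,4,5,5-tetramethyl-1,3,2-dioxaborolane CC(C)OB1OC(C)(C)C(C)(C)O1
Why: Bromine–lithium exchange at −78 °C outruns any reaction of the allyl or acetal groups. The pinacol ester is preferred to the free boronic acid because ortho-alkoxy arylboron compounds protodeboronate less readily as esters.

Step 12
Reactants: 20 3-methylbut-2-en-1-ol (prenol)
Product: 21 [(2R)-3,3-dimethyloxiran-2-yl]methanol
Conditions: Ti(OiPr)4 (10 mol %), D-(−)-diethyl tartrate (12 mol %), t-BuOOH, 4 Å molecular sieves, CH2Cl2, −20 °C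
Reagents that add atoms: tert-butyl hydroperoxide CC(C)(C)OO
Why: Sharpless asymmetric epoxidation; the unnatural D-(−)-tartrate delivers oxygen to the face that gives the 2R epoxy alcohol (L-(+)-tartrate gives 2S epoxides from primary allylic alcohols of this pattern). This centre becomes C3'' of the target.

Step 13
Reactants: 21 [(2R)-3,3-dimethyloxiran-2-yl]methanol
Product: 22 (2S)-3,3-dimethyloxirane-2-carbaldehyde
Conditions: TEMPO (10 mol %), PhI(OAc)2 (1.1 equiv), CH2Cl2, 0 °C to rt; used as a CH2Cl2 solution
Reagents that add atoms: none
Why: Oxoammonium-mediated oxidation of the primary alcohol under neutral conditions leaves the epoxide and its stereocentre untouched. The descriptor changes from R to S only because the formyl group outranks the ring carbon.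

Step 14
Reactants: 11 5-hydroxy-3-iodo-6,8,8-trimethyl-4H,8H-pyrano[2,3-h]chromen-4-one; 19 2-[2,4-bis(methoxymethoxy)-5-(prop-2-en-1-yloxy)phenyl]-4,4,5,5-tetramethyl-1,3,2-dioxaborolane
Product: 23 3-[2,4-bis(methoxymethoxy)-5-(prop-2-en-1-yloxy)phenyl]-5-hydroxy-6,8,8-trimethyl-4H,8H-pyrano[2,3-h]chromen-4-one
Conditions: Pd(dppf)Cl2 (5 mol %), K2CO3, 1,4-dioxane/H2O, 70 °C
Reagents that add atoms: none
Why: Suzuki–Miyaura coupling of a 3-iodochromone with an arylboronate, the standard isoflavone construction. Oxidative addition into the iodide is expected to be much faster than ionisation of the allyl aryl ether.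

Step 15
Reactants: 23 3-[2,4-bis(methoxymethoxy)-5-(prop-2-en-1-yloxy)phenyl]-5-hydroxy-6,8,8-trimethyl-4H,8H-pyrano[2,3-h]chromen-4-one
Product: 24 3-[2,4-dihydroxy-5-(prop-2-en-1-yloxy)phenyl]-5-hydroxy-6,8,8-trimethyl-4H,8H-pyrano[2,3-h]chromen-4-one
Conditions: HCl (cat.), MeOH/THF, 45 °C
Reagents that add atoms: none
Why: Acid-catalysed acetal exchange removes both methoxymethyl groups; the chromene, the allyl ether and the chromone tolerate this, and no ionisable carbinol is present yet.

Step 16
Reactants: 24 3-[2,4-dihydroxy-5-(prop-2-en-1-yloxy)phenyl]-5-hydroxy-6,8,8-trimethyl-4H,8H-pyrano[2,3-h]chromen-4-one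
Product: 25 4',5-dihydroxy-6-methyl-5'-(prop-2-en-1-yloxy)coumaronochromone bearing ring F at O7/C8 (pentacyclic phenol)
Conditions: DDQ (1.1 equiv), 1,4-dioxane, rt
Reagents that add atoms: none
Why: Dehydrogenative cyclisation of a 2'-hydroxyisoflavone to a coumaronochromone: two-electron oxidation of the electron-rich ring D (or of the enol formed by reversible oxa-Michael addition) makes C2 electrophilic, the 2'-oxygen closes the furan ring and the system rearomatises. The 4'-hydroxyl is para to C1' and cannot reach C2, so it stays free for the next step.

Step 17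
Reactants: 25 4',5-dihydroxy-6-methyl-5'-(prop-2-en-1-yloxy)coumaronochromone bearing ring F at O7/C8; 22 (2S)-3,3-dimethyloxirane-2-carbaldehyde
Product: 28 5'-O-(prop-2-en-1-yl) ether of the target: ring E closed on C3'/O4' as the (3''R,4''S)-trans-3'',4''-diol, via bis(chloromagnesium) phenoxide 26 (not isolated), via threo epoxy alcohol adduct 27 (not isolated)
Conditions: i-PrMgCl (2.05 equiv), CH2Cl2/THF, −40 °C; 22 (1.5 equiv), −40 to 0 °C; then BF3·OEt2 (3 equiv), −78 to −30 °C; aq. NaHCO3
Reagents that add atoms: none
Why: Proposed new method: magnesium phenoxide 26 binds the aldehyde oxygen of 22 and its ortho carbon C3' attacks the carbonyl through a six-membered phenoxide–magnesium–carbonyl array, the mechanism of the known ortho-specific hydroxyalkylation of magnesium phenoxides with alpha-alkoxy aldehydes, which is the closest known reaction type; an alpha,beta-epoxy aldehyde has not been used as the partner and the tandem ring closure is new. The new stereocentre C4'' is controlled by the stereocentre of 22: divalent magnesium bridges the carbonyl and epoxide oxygens, the CMe2 carbon blocks one face of this chelate and the arene adds on the hydrogen side, which for the 2S aldehyde gives the 4''S (threo) alkoxide 27. C3'' comes from the Sharpless step and none of its bonds is broken here. BF3·OEt2 then activates the oxirane and the 4'-oxygen opens it at the tertiary carbon in a 6-endo-tet closure that forms ring E, the mode known from acid-mediated cyclisation of o-(2,3-epoxy-3-methylbutyl)phenols to 3-hydroxy-2,2-dimethylchromans; the diol is therefore trans. Site selectivity on the arene is secured by the substrate: C5' is capped by the allyl ether, ring A has no free carbon and the 4'-phenoxide is only cross-conjugated with the chromone carbonyl, so C3' is the one nucleophilic ortho position. Selectivity at the oxirane rests on the tertiary carbon carrying the positive charge under Lewis acid, whereas 5-exo attack would need inversion at the secondary carbon next to the alkoxide. Keeping the benzylic oxygen as a metal alkoxide until work-up guards C4'' against ionisation.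

Step 18
Reactants: 28 5'-O-(prop-2-en-1-yl) ether of the target
Product: 29 target CNP0351839.1: 5,5'-dihydroxy-6-methylcoumaronochromone bearing ring F at O7/C8 and the (3''R,4''S)-trans-3'',4''-dihydroxy-2'',2''-dimethyldihydropyran ring E at C3'/O4'
Conditions: Pd(PPh3)4 (5 mol %), morpholine (10 equiv), THF, rt
Reagents that add atoms: none
Why: Zerovalent palladium ionises the aryl allyl ether to a π-allyl complex that morpholine intercepts. The medium is neutral to weakly basic, so the acid-labile C4'' carbinol, the chromene and the chelated phenol are untouched.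

Compound list

1 | 2-methylbenzene-1,3-diol (2-methylresorcinol) | Cc1c(O)cccc1O | starting material
2 | 2-methyl-1,3-di(propan-2-yloxy)benzene | Cc1c(OC(C)C)cccc1OC(C)C | intermediate
3 | 4,4,5,5-tetramethyl-2-[4-methyl-3,5-di(propan-2-yloxy)phenyl]-1,3,2-dioxaborolane | Cc1c(OC(C)C)cc(B2OC(C)(C)C(C)(C)O2)cc1OC(C)C | intermediate
4 | 4-methyl-3,5-di(propan-2-yloxy)phenol | Cc1c(OC(C)C)cc(O)cc1OC(C)C | intermediate
5 | 1-[6-hydroxy-3-methyl-2,4-di(propan-2-yloxy)phenyl]ethan-1-iminium chloride | CC(=[NH2+])c1c(O)cc(OC(C)C)c(C)c1OC(C)C.[Cl-] | intermediate
6 | 1-[6-hydroxy-3-methyl-2,4-di(propan-2-yloxy)phenyl]ethan-1-one | CC(=O)c1c(O)cc(OC(C)C)c(C)c1OC(C)C | intermediate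
7 | (2E)-3-(dimethylamino)-1-[6-hydroxy-3-methyl-2,4-di(propan-2-yloxy)phenyl]prop-2-en-1-one | CN(C)/C=C/C(=O)c1c(O)cc(OC(C)C)c(C)c1OC(C)C | intermediate
8 | 3-iodo-6-methyl-5,7-di(propan-2-yloxy)-4H-chromen-4-one | Cc1c(OC(C)C)cc2occ(I)c(=O)c2c1OC(C)C | intermediate
9 | 5,7-dihydroxy-3-iodo-6-methyl-4H-chromen-4-one | Cc1c(O)cc2occ(I)c(=O)c2c1O | intermediate
10 | 3-methylbut-2-enal (prenal) | CC(C)=CC=O | starting material
11 | 5-hydroxy-3-iodo-6,8,8-trimethyl-4H,8H-pyrano[2,3-h]chromen-4-one | Cc1c2c(c3occ(I)c(=O)c3c1O)C=CC(C)(C)O2 | intermediate
12 | 4,6-dibromobenzene-1,3-diol | Oc1cc(O)c(Br)cc1Br | starting material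
13 | 1,5-dibromo-2,4-bis(methoxymethoxy)benzene | COCOc1cc(OCOC)c(Br)cc1Br | intermediate
14 | [5-bromo-2,4-bis(methoxymethoxy)phenyl]lithium | [Li]c1cc(Br)c(OCOC)cc1OCOC | intermediate
15 | dimethyl [5-bromo-2,4-bis(methoxymethoxy)phenyl]boronate | COB(OC)c1cc(Br)c(OCOC)cc1OCOC | intermediate
16 | 5-bromo-2,4-bis(methoxymethoxy)phenol | Oc1cc(Br)c(OCOC)cc1OCOC | intermediate
17 | 1-bromo-2,4-bis(methoxymethoxy)-5-(prop-2-en-1-yloxy)benzene | C=CCOc1cc(Br)c(OCOC)cc1OCOC | intermediate
18 | [2,4-bis(methoxymethoxy)-5-(prop-2-en-1-yloxy)phenyl]lithium | [Li]c1cc(OCC=C)c(OCOC)cc1OCOC | intermediate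
19 | 2-[2,4-bis(methoxymethoxy)-5-(prop-2-en-1-yloxy)phenyl]-4,4,5,5-tetramethyl-1,3,2-dioxaborolane | C=CCOc1cc(B2OC(C)(C)C(C)(C)O2)c(OCOC)cc1OCOC | intermediate
20 | 3-methylbut-2-en-1-ol (prenol) | CC(C)=CCO | starting material
21 | [(2R)-3,3-dimethyloxiran-2-yl]methanol | OC[C@H]1OC1(C)C | intermediate
22 | (2S)-3,3-dimethyloxirane-2-carbaldehyde | O=C[C@H]1OC1(C)C | intermediate
23 | 3-[2,4-bis(methoxymethoxy)-5-(prop-2-en-1-yloxy)phenyl]-5-hydroxy-6,8,8-trimethyl-4H,8H-pyrano[2,3-h]chromen-4-one | Cc1c2c(c3occ(-c4cc(OCC=C)c(OCOC)cc4OCOC)c(=O)c3c1O)C=CC(C)(C)O2 | intermediate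
24 | 3-[2,4-dihydroxy-5-(prop-2-en-1-yloxy)phenyl]-5-hydroxy-6,8,8-trimethyl-4H,8H-pyrano[2,3-h]chromen-4-one | Cc1c2c(c3occ(-c4cc(OCC=C)c(O)cc4O)c(=O)c3c1O)C=CC(C)(C)O2 | intermediate
25 | pentacyclic phenol (rings A, B, C, D, F): 4',5-dihydroxy-6-methyl-5'-(prop-2-en-1-yloxy)coumaronochromone with the 2,2-dimethyl-2H-pyran ring F on O7/C8 | Cc1c2c(c3oc4oc5cc(O)c(OCC=C)cc5c4c(=O)c3c1O)C=CC(C)(C)O2 | intermediate
26 | bis(chloromagnesium) salt of 25 at O5 and O4' | Cc1c2c(c3oc4oc5cc(O[Mg]Cl)c(OCC=C)cc5c4c(=O)c3c1O[Mg]Cl)C=CC(C)(C)O2 | intermediate
27 | 25 carrying at C3' the (S)-[(2R)-3,3-dimethyloxiran-2-yl](hydroxy)methyl group (threo adduct, present as its magnesium salt) | Cc1c2c(c3oc4oc5c([C@H](O)[C@H]6OC6(C)C)c(O)c(OCC=C)cc5c4c(=O)c3c1O)C=CC(C)(C)O2 | intermediate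
28 | 5'-O-(prop-2-en-1-yl) ether of the target, (3''R,4''S)-trans-diol | Cc1c2c(c3oc4oc5c6c(c(OCC=C)cc5c4c(=O)c3c1O)OC(C)(C)[C@H](O)[C@H]6O)C=CC(C)(C)O2 | intermediate
29 | CNP0351839.1, (3''R,4''S) | Cc1c2c(c3oc4oc5c6c(c(O)cc5c4c(=O)c3c1O)OC(C)(C)[C@H](O)[C@H]6O)C=CC(C)(C)O2 | target

Total: 18 steps. Longest linear sequence: 12 steps (steps 1–7 and 14–18); the ring D boronate takes 4 steps (8–11) and the epoxy aldehyde 2 steps (12–13).

Least certain steps

**Step 17 (key step, without direct precedent).**
- What may go wrong: the doubly magnesiated phenoxide may be too insoluble or too weakly nucleophilic at C3', so that hemiacetal formation at oxygen or decomposition of the aldehyde takes over. Chelation of the epoxide oxygen may be too weak, so that the arene adds with poor facial selectivity. The alkoxide may undergo Payne rearrangement before ring closure, or the benzylic C–O bond may ionise once the Lewis acid is added.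
- Fallback (known reactions, from 25 back to 28): ortho-iodination of 25 with I2 and morpholine should give the 3'-iodide F1. Deprotonation of both phenols with MeMgCl and iodine–magnesium exchange with i-PrMgCl·LiCl gives the arylmagnesium species F2, which adds to 22 to give 27 together with its C4'' epimer F3. After work-up, pyridinium p-toluenesulfonate closes both to 28 and the cis-diol F4. If the epimers are formed in a poor ratio or do not separate, MnO2 oxidises the benzylic alcohol of the mixture to the hydroxy ketone F5, and hydroxyl-directed reduction with Me4NBH(OAc)3 (Evans–Saksena type, hydride delivered from the C3'' oxygen) returns the trans-diol 28.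

**Step 16.**
- What may go wrong: over-oxidation of the hydroxyquinol ring D to quinones or intermolecular phenol coupling may outrun ring closure, and the product is itself an electron-rich phenol open to further oxidation.
- Fallback (from 6 back to 25; ring C closed by addition–elimination instead of dehydrogenation): treating 6 with CS2 and KOtBu and then MeI gives the 2-(methylsulfanyl)chromone F6. N-Iodosuccinimide gives the 3-iodide F7, BCl3 the diol F8, and prenal with ethylenediammonium diacetate the pyranochromone F9. Suzuki–Miyaura coupling with 19 gives the 2-(methylsulfanyl)isoflavone F10, and HCl in MeOH frees the diphenol F11. Its 2'-hydroxyl then displaces methanethiol at C2 (K2CO3, DMF, 80 °C) to give 25 without any oxidant.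

**Step 7.**
- What may go wrong: the amine catalyst may add to C2 of the iodochromone and open the pyrone ring, and condensation at the carbonyl-deactivated C8 may be slow enough for self-condensation of prenal to dominate.
- Fallback (from 9 back to 11): alkylation of the 7-hydroxyl with 3-chloro-3-methylbut-1-yne (K2CO3, KI, CuI cat., acetone) gives the aryl 1,1-dimethylpropargyl ether F12. Heating in xylene brings about the aryl propargyl Claisen rearrangement, 1,5-hydrogen shift and electrocyclisation to 11; C8 is the only ortho carbon that can rearomatise.

**Step 12.**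
- What may go wrong: loss of the small, water-soluble, volatile epoxy alcohol on isolation, and incomplete enantioselection, which would carry through as the enantiomer of the target because 25 is achiral.
- Fallback (from 10 directly to 22): asymmetric epoxidation of prenal with H2O2 under iminium–enamine catalysis by a diarylprolinol trimethylsilyl ether gives 22 in one step and passes through no new compound (F0). The S catalyst is expected to give the 2S aldehyde by analogy with beta-monosubstituted enals; the sense would be confirmed by reduction to 21. Selectivity with beta,beta-disubstituted enals is generally lower, which is why this is the reserve and not the first choice.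

Further compounds

F1 | step 17 | 3'-iodo derivative of 25 | Cc1c2c(c3oc4oc5c(I)c(O)c(OCC=C)cc5c4c(=O)c3c1O)C=CC(C)(C)O2
F2 | step 17 | 3'-(chloromagnesio) bis(chloromagnesium phenoxide) from F1 | Cc1c2c(c3oc4oc5c([Mg]Cl)c(O[Mg]Cl)c(OCC=C)cc5c4c(=O)c3c1O[Mg]Cl)C=CC(C)(C)O2
F3 | step 17 | C4'' epimer of 27, (R)-carbinol with (2R)-oxirane (erythro adduct) | Cc1c2c(c3oc4oc5c([C@@H](O)[C@H]6OC6(C)C)c(O)c(OCC=C)cc5c4c(=O)c3c1O)C=CC(C)(C)O2
F4 | step 17 | (3''R,4''R)-cis-diol, C4'' epimer of 28 | Cc1c2c(c3oc4oc5c6c(c(OCC=C)cc5c4c(=O)c3c1O)OC(C)(C)[C@H](O)[C@@H]6O)C=CC(C)(C)O2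
F5 | step 17 | (3''S)-3''-hydroxy-4''-oxo analogue of 28 | Cc1c2c(c3oc4oc5c6c(c(OCC=C)cc5c4c(=O)c3c1O)OC(C)(C)[C@H](O)C6=O)C=CC(C)(C)O2
F6 | step 16 | 6-methyl-2-(methylsulfanyl)-5,7-di(propan-2-yloxy)-4H-chromen-4-one | CSc1cc(=O)c2c(OC(C)C)c(C)c(OC(C)C)cc2o1
F7 | step 16 | 3-iodo-6-methyl-2-(methylsulfanyl)-5,7-di(propan-2-yloxy)-4H-chromen-4-one | CSc1oc2cc(OC(C)C)c(C)c(OC(C)C)c2c(=O)c1I
F8 | step 16 | 5,7-dihydroxy-3-iodo-6-methyl-2-(methylsulfanyl)-4H-chromen-4-one | CSc1oc2cc(O)c(C)c(O)c2c(=O)c1I
F9 | step 16 | 5-hydroxy-3-iodo-6,8,8-trimethyl-2-(methylsulfanyl)-4H,8H-pyrano[2,3-h]chromen-4-one | Cc1c2c(c3oc(SC)c(I)c(=O)c3c1O)C=CC(C)(C)O2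
F10 | step 16 | 2-(methylsulfanyl) analogue of 23 | Cc1c2c(c3oc(SC)c(-c4cc(OCC=C)c(OCOC)cc4OCOC)c(=O)c3c1O)C=CC(C)(C)O2
F11 | step 16 | 2-(methylsulfanyl) analogue of 24 | Cc1c2c(c3oc(SC)c(-c4cc(OCC=C)c(O)cc4O)c(=O)c3c1O)C=CC(C)(C)O2
F12 | step 7 | 5-hydroxy-3-iodo-6-methyl-7-[(2-methylbut-3-yn-2-yl)oxy]-4H-chromen-4-one | Cc1c(OC(C)(C)C#C)cc2occ(I)c(=O)c2c1O
F0 | step 12 | none | none
A1 | alternative 1 | 5,5'-bis(methoxymethyl) 3'',4''-bis(tert-butyldimethylsilyl) ether of the target | Cc1c2c(c3oc4oc5c6c(c(OCOC)cc5c4c(=O)c3c1OCOC)OC(C)(C)[C@H](O[Si](C)(C)C(C)(C)C)[C@H]6O[Si](C)(C)C(C)(C)C)C=CC(C)(C)O2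
A2 | alternative 1 | 3-lithio-2-(methylsulfanyl)benzofuran carrying rings D and E (5'-O-methoxymethyl, diol as bis-silyl ether) | CSc1oc2c3c(c(OCOC)cc2c1[Li])OC(C)(C)[C@H](O[Si](C)(C)C(C)(C)C)[C@H]3O[Si](C)(C)C(C)(C)C
A3 | alternative 1 | ring A/F salicylate acetonide (2,2-dimethyl-1,3-benzodioxin-4-one with 5-O-methoxymethyl, 6-methyl and ring F) | Cc1c2c(c3OC(C)(C)OC(=O)c3c1OCOC)C=CC(C)(C)O2
A4 | alternative 2 | (3R,4S)-5-(benzyloxy)-3-hydroxy-8-(methoxymethoxy)-2,2-dimethylchromane-4-carbaldehyde | C(c1ccccc1)Oc1c2c(c(OCOC)cc1)OC(C)(C)[C@H](O)[C@H]2C=O
A5 | alternative 2 | 2-[3-(benzyloxy)-6-(methoxymethoxy)-2-(2-oxoethyl)phenoxy]-2-methylpropanal | O=CCc1c(OCc2ccccc2)ccc(OCOC)c1OC(C)(C)C=O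
A6 | alternative 3 | (3''R,4''S)-trans-diol of the ring F-less 7,5'-di-O-acetyl coumaronochromone | Cc1c(OC(C)=O)cc2oc3oc4c5c(c(OC(C)=O)cc4c3c(=O)c2c1O)OC(C)(C)[C@H](O)[C@H]5O
A7 | alternative 3 | ring E chromene of the ring F-less 7,5'-di-O-acetyl coumaronochromone | Cc1c(OC(C)=O)cc2oc3oc4c5c(c(OC(C)=O)cc4c3c(=O)c2c1O)OC(C)(C)C=C5
A8 | alternative 3 | 3'',4''-epoxide of A7 with its oxygen on the face of the C3'' hydroxyl of A6 | Cc1c(OC(C)=O)cc2oc3oc4c5c(c(OC(C)=O)cc4c3c(=O)c2c1O)OC(C)(C)[C@@H]6O[C@@H]65
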